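## The problem

The target 28 is a depside. Ring A (C1 acyl carbon, C2 OH, C4 OMe, C6 2-oxoheptyl) is joined through its carboxyl carbon to O4' of ring B (C1' COOH, C2' OMe, C4' O-acyl, C6' 2-oxoheptyl) by one aryl ester bond. There is no ring fusion and no stereocenter, so the synthesis has to control only regiochemistry and chemoselectivity. Both rings have the same carbon skeleton, a benzoic acid flanked by an oxygen and a CH2C(=O)C5H11 chain, but their oxygens are differentiated in opposite senses (ring A: O2 free, O4 methylated; ring B: O2' methylated, O4' acylated), so one symmetric resorcinol precursor cannot serve both. Each carboxyl is di-ortho-substituted and therefore slow to esterify or hydrolyse. Each also lies next to an enolisable benzyl ketone, which closes onto an activated or protonated carboxyl to give a lactol or a 3-pentylisocoumarin. The inter-ring aryl ester is an activated ester that will not survive hydroxide, alkoxides, amines or organometallic reagents, so all such chemistry must come before it and the end-game is limited to dilute acid and hydrogenolysis. The feature that opens ring B to a short construction is that its carboxyl carbon and its benzylic carbon sit on the adjacent ring carbons C1' and C6', with the C2' methoxy group beside C1'. That is the pattern a 3-alkoxyaryne spanning C1'–C6' leaves when it inserts into a C–C bond of a malonate.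

## Retrosynthesis

**End-game.** The target 28 is traced back to the diketone 27 by cutting the two O–CH2Ph bonds (ring A ether at O2, ring B ester at C1'). One neutral hydrogenolysis releases both, and nothing acidic or basic touches the depside afterwards. Compound 27 comes from ketal 26 by hydrolysis of the dioxolane on the ring A chain. The ketal is needed only for the esterification; it is removed at the ester stage, before the ring B acid is free to form a lactol.

**Depside bond.** Cutting the C(=O)–O4' bond of 26 gives the ring A acid 25 and the ring B phenol 18, two fragments of similar size. This is the only disconnection that divides the molecule into halves, and it places the one hindered esterification at the convergence point. The ring A ketone must be masked (dioxolane in 25), because a free 2-oxoalkyl group closes onto the activated carboxyl. The ring B ketone in 18 can stay free, since only the para-ester-acidified phenol is acylated under amine catalysis.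

**Ring B side chain.** Phenol 18 comes from its 4-methoxybenzyl ether 17. Cutting the C(=O)–C5H11 bond of 17 leads to Weinreb amide 15 and pentylmagnesium bromide 16; 15 comes from acid 14, and 14 from the dibenzyl homophthalate 13 by hydrolysis of the unhindered aliphatic ester. The 2,6-disubstituted aromatic ester is slow enough to be left alone by hydroxide and by the Grignard reagent, so the two carboxyls of 13 are differentiated by sterics alone, with no extra protecting group.

**Key disconnection.** In 13 the C6'–CH2 and C1'–C(=O) bonds are cut together. This returns aryne 12, released from the silylaryl triflate 10, and dibenzyl malonate 11. Against stepwise routes (ortho-metalation and carboxylation, then homologation), it sets both ortho carbon substituents in one operation, and the C2' methoxy group decides which carbon receives which. The malonate's benzyl groups make the aromatic ester of 13 the final protecting group of the ring B acid. The forward reaction must be regioselective on an unsymmetrical aryne and must favour insertion over simple arylation.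

**Aryne precursor.** Triflate 10 is cut at O–S and C–Si to carbamate 8, and 8 at C6–Si to the N-isopropylcarbamate 5 of phenol 4. The carbamate has only one free ortho position, so silicon can only go where it is needed. Phenol 4 comes from aldehyde 2 by replacing the formyl carbon with oxygen (Baeyer–Villiger oxidation), and 2 from commercial 4-hydroxy-2-methoxybenzaldehyde 1 by etherification. Starting from 1, which already carries the methyl ether, saves one alkylation compared with 2,4-dihydroxybenzaldehyde. The 4-methoxybenzyl ether is chosen for O4' because it survives fluoride, hydroxide and Grignard reagent and leaves oxidatively beside the benzyl ester.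

**Ring A.** Acid 25 is traced to its methyl ester 24, to ketone 23, and by cutting the CH2–C(=O) bond to toluate 21 and N-methoxy-N-methylhexanamide 22. Toluate 21 comes from commercial methyl orsellinate 19 through the 4-O-methyl ether 20. A second aryne sequence for ring A would need a different silylaryl triflate (benzyloxy next to the triple bond) and five more steps, whereas 19 already contains every ring A carbon except the hexanoyl unit. The chelated 2-OH of 19 allows O4 to be methylated first, and benzyl on O2 is removed in the final hydrogenolysis.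

## Roads not taken

Alternative 1: The C6–CH2 bond of ring A is cut and formed by carboxylate-directed C–H activation. 2,4-Dimethoxybenzoic acid A1 and the sulfoxonium ylide A2 would react under a ruthenium arene chloride catalyst with an acetate base; the acylmethylated acid closes to 6,8-dimethoxy-3-pentyl-1H-isochromen-1-one A3.
- Merits: one step from a commercial acid, no pre-functionalised arene, the chain at the ketone oxidation level, and unambiguous regiochemistry because only one ortho C–H is present. For installing the chain this is clearly shorter than either the five-step precursor synthesis for ring B or the toluate sequence for ring A used here.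
- Weak points: A3 stores the keto acid as the enol lactone that the target must avoid. It has to be reopened with hydroxide, the peri methyl ether has to be cleaved selectively, and the liberated keto acid still needs ketalisation and O2 protection before it can be esterified. The net saving over 19 → 25 is therefore small. Ring B would need a 4-protected 2-methoxybenzoic acid and the same lactone opening, followed by re-esterification of a hindered acid as its benzyl ester.
- Comparison: the aryne insertion delivers ring B already open, with the aromatic carboxyl as the final benzyl ester and the side-chain carbon as a separately addressable ester.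

Alternative 2: Ring B is cut at C1'–C2' and C5'–C6' and assembled by a Diels–Alder reaction of the ketene-acetal diene A4 with the ynoate A5 (racemic). Elimination of an alcohol molecule and loss of the silyl group then aromatise to benzyl 2-[2-(tert-butyldimethylsilyloxy)heptyl]-4-hydroxy-6-methoxybenzoate A6 (racemic).
- Merits: the ring is made with O2' methylated and O4' free, so no protecting group is needed at O4'. The ester is benzyl from the start. The phenol for depside formation is reached in fewer steps than 18.
- Weak points: a β-alkyl ynoate is a sluggish dienophile and the diene is moisture-sensitive, so the cycloaddition needs forcing conditions. The chain arrives at the alcohol oxidation level with a stereocenter that has to be destroyed later. That costs a desilylation and an oxidation, and the freed hydroxyl sits where it lactonises onto the neighbouring benzyl ester to a dihydroisocoumarin. If that unmasking is postponed until after the depside bond, fluoride and an oxidant meet the aryl ester.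
- Comparison: the chosen plan pays with a longer precursor synthesis. In return it has a room-temperature key step of a known regiochemical type, a chain that never passes through an alcohol, and no lactonisation trap.

Alternative 3: The depside C–O bond and the C1–C6 bond of ring A are cut. Thermolysis of the diketo-dioxinone A7 would release an acylketene that is captured by the ring B phenol A8. A tertiary amine base then folds the triketo aryl ester by aldol condensation and aromatises ring A to the depside A9.
- Merits: the inter-ring ester is formed without activating a di-ortho-substituted benzoic acid. That operation (step 16) is the weakest one of the chosen plan, and in this respect Alternative 3 is better. Ring A also appears with its 2-OH free.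
- Weak points: A9 carries a 2,4-dihydroxy ring A, so a selective O4 methylation on a base-sensitive depside is added at a late stage. A7 is a labile polycarbonyl compound that needs its own multistep synthesis. The aryl β-ketoester intermediates can lose the phenol again or cyclise to pyranones. Ring B is not addressed at all: A8 still has to be made, most directly by the aryne insertion itself.
- Comparison: the chosen plan uses stable, fully aromatic fragments and a conventional coupling; the price is the hindered esterification, for which a fallback is given.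

Key step: step 6

Remark: the target is taken as the open-chain keto acid as drawn; reversible lactol formation between the ring B carboxyl and its neighbouring ketone in solution does not change the constitution aimed at.

## Route

Step 1
Reactants: 1 4-hydroxy-2-methoxybenzaldehyde
Product: 2 2-methoxy-4-(4-methoxybenzyloxy)benzaldehyde
Conditions: PMBCl, K2CO3, KI (cat.), DMF, 60 °C
Reagents that add atoms: 4-methoxybenzyl chloride, COc1ccc(CCl)cc1
Why: Williamson etherification of the only phenol, whose phenoxide forms readily because of the para formyl group; the aldehyde is inert to carbonate.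

Step 2
Reactants: 2 2-methoxy-4-(4-methoxybenzyloxy)benzaldehyde
Product: 4 2-methoxy-4-(4-methoxybenzyloxy)phenol, via aryl formate 3 (not isolated)
Conditions: mCPBA, CH2Cl2, 0 °C → rt; then K2CO3 (cat.), MeOH, rt
Reagents that add atoms: 3-chloroperoxybenzoic acid, O=C(OO)c1cccc(Cl)c1
Why: Baeyer–Villiger (Dakin-type) oxidation; the ortho/para-dialkoxyaryl group migrates in preference to hydrogen, and the aryl formate is methanolysed in the same flask. Benzyl-type ethers are inert to the peracid.

Step 3
Reactants: 4 2-methoxy-4-(4-methoxybenzyloxy)phenol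
Product: 5 2-methoxy-4-(4-methoxybenzyloxy)phenyl N-isopropylcarbamate
Conditions: i-PrNCO, Et3N (cat.), CH2Cl2, rt
Reagents that add atoms: isopropyl isocyanate, CC(C)N=C=O
Why: Base-catalysed addition of the phenol to an isocyanate gives the secondary carbamate, which serves as the directing group and can later be removed under mild base.

Step 4
Reactants: 5 2-methoxy-4-(4-methoxybenzyloxy)phenyl N-isopropylcarbamate
Product: 8 2-methoxy-4-(4-methoxybenzyloxy)-6-(trimethylsilyl)phenyl N-isopropylcarbamate, via N-silyl carbamate 6 (not isolated), via N-silyl 6-trimethylsilyl carbamate 7 (not isolated)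
Conditions: TBSOTf, TMEDA, Et2O, 0 °C → rt; then n-BuLi, TMEDA, −78 °C; then TMSCl, −78 °C → rt; aq. NaHSO4
Reagents that add atoms: chlorotrimethylsilane, C[Si](C)(C)Cl; tert-butyldimethylsilyl trifluoromethanesulfonate, CC(C)(C)[Si](C)(C)OS(=O)(=O)C(F)(F)F (its silyl group is carried only by 6 and 7)
Why: Directed ortho-metalation; N-silylation makes the carbamate a tertiary directing group, and the only free position ortho to it is C6, so the aryllithium is silylated there. The N–Si bond is hydrolysed at work-up.

Step 5
Reactants: 8 2-methoxy-4-(4-methoxybenzyloxy)-6-(trimethylsilyl)phenyl N-isopropylcarbamate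
Product: 10 2-methoxy-4-(4-methoxybenzyloxy)-6-(trimethylsilyl)phenyl trifluoromethanesulfonate, via silyl phenol 9 (not isolated)
Conditions: DBU, Et2NH, MeCN, 40 °C; then PhNTf2, rt
Reagents that add atoms: N-phenylbis(trifluoromethanesulfonimide), O=S(=O)(N(c1ccccc1)S(=O)(=O)C(F)(F)F)C(F)(F)F
Why: E1cB cleavage of the secondary carbamate (the isocyanate is trapped by diethylamine) gives the phenoxide, which is triflated in the same flask by the mild triflimide. The aryl–silicon bond and the benzyl-type ether are not affected.

Step 6
Reactants: 10 2-methoxy-4-(4-methoxybenzyloxy)-6-(trimethylsilyl)phenyl trifluoromethanesulfonate; 11 dibenzyl malonate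
Product: 13 benzyl 2-(2-benzyloxy-2-oxoethyl)-6-methoxy-4-(4-methoxybenzyloxy)benzoate, via aryne 12 (not isolated)
Conditions: 11 (1.5 equiv), KF, 18-crown-6, THF, rt
Reagents that add atoms: none
Why: Fluoride attacks silicon in 10 and triflate leaves, giving aryne 12 with its triple bond between the carbons that become C1' and C6'. The potassium enolate of 11 adds to the aryne carbon remote from the methoxy group (future C6'), because the aryl anion that develops at C1' is stabilised inductively by the neighbouring C2' oxygen and the aryne is distorted towards attack at the far carbon. The aryl anion then attacks an ester carbonyl of the malonate unit (4-exo-trig) to give a benzocyclobutenoxide; opening of this four-membered ring leaves the benzyl ester on C1' and an ester-stabilised benzylic anion that is protonated, so no ring remains and no stereocenter is formed. The closest known reaction type is the fluoride-induced insertion of 3-alkoxyarynes into the carbon–carbon σ-bond of malonates and β-ketoesters (aryne acyl-alkylation). The step needs regioselectivity, which the C2' methoxy group beside the triple bond secures, and chemoselectivity for insertion over simple α-arylation by proton transfer to the aryl anion, for which malonates under KF/18-crown-6 in THF are the established case. The excess of 11 should keep the more acidic product from competing for the aryne, and the 4-methoxybenzyl ether and benzyl esters are inert to fluoride.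

Step 7
Reactants: 13 benzyl 2-(2-benzyloxy-2-oxoethyl)-6-methoxy-4-(4-methoxybenzyloxy)benzoate
Product: 14 2-[2-(benzyloxycarbonyl)-3-methoxy-5-(4-methoxybenzyloxy)phenyl]acetic acid
Conditions: LiOH·H2O (1.1 equiv), THF/H2O, 0 °C → rt; then 1 M HCl to pH 3
Reagents that add atoms: lithium hydroxide, [Li+].[OH-]
Why: Saponification of the unhindered aliphatic ester; the di-ortho-substituted aromatic benzyl ester is shielded from hydroxide, as in the selective hydrolysis of homophthalate diesters.

Step 8
Reactants: 14 2-[2-(benzyloxycarbonyl)-3-methoxy-5-(4-methoxybenzyloxy)phenyl]acetic acid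
Product: 15 benzyl 2-methoxy-6-{2-[methoxy(methyl)amino]-2-oxoethyl}-4-(4-methoxybenzyloxy)benzoate
Conditions: MeNHOMe·HCl, EDC·HCl, HOBt, i-Pr2NEt, CH2Cl2, 0 °C → rt
Reagents that add atoms: N,O-dimethylhydroxylamine hydrochloride, CNOC.Cl
Why: Carbodiimide amidation of an unhindered arylacetic acid to the Weinreb amide; no other group in 14 reacts under these conditions.

Step 9
Reactants: 15 benzyl 2-methoxy-6-{2-[methoxy(methyl)amino]-2-oxoethyl}-4-(4-methoxybenzyloxy)benzoate; 16 pentylmagnesium bromide
Product: 17 benzyl 2-methoxy-4-(4-methoxybenzyloxy)-6-(2-oxoheptyl)benzoate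
Conditions: C5H11MgBr (2.5 equiv), THF, −78 → 0 °C; sat. aq. NH4Cl
Reagents that add atoms: none
Why: Weinreb ketone synthesis; the chelated tetrahedral adduct prevents over-addition, and the di-ortho-substituted benzyl benzoate is too hindered to compete at low temperature.

Step 10
Reactants: 17 benzyl 2-methoxy-4-(4-methoxybenzyloxy)-6-(2-oxoheptyl)benzoate
Product: 18 benzyl 4-hydroxy-2-methoxy-6-(2-oxoheptyl)benzoate
Conditions: DDQ, CH2Cl2/pH 7 buffer, 0 °C → rt
Reagents that add atoms: none
Why: Oxidative cleavage of the 4-methoxybenzyl ether (hydride abstraction, then hydrolysis of the oxocarbenium ion); the benzyl ester lacks the activating methoxy group, and the ester-bearing phenol that is released is too electron-poor to be oxidised further.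

Step 11
Reactants: 19 methyl 2,4-dihydroxy-6-methylbenzoate
Product: 20 methyl 2-hydroxy-4-methoxy-6-methylbenzoate
Conditions: MeI (1.05 equiv), K2CO3, acetone, reflux
Reagents that add atoms: iodomethane, CI
Why: Williamson methylation of the more acidic, unchelated 4-hydroxyl; the 2-hydroxyl is hydrogen-bonded to the ester carbonyl and reacts much more slowly.

Step 12
Reactants: 20 methyl 2-hydroxy-4-methoxy-6-methylbenzoate
Product: 21 methyl 2-(benzyloxy)-4-methoxy-6-methylbenzoate
Conditions: BnBr, K2CO3, DMF, 60 °C
Reagents that add atoms: benzyl bromide, BrCc1ccccc1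
Why: Williamson benzylation of the remaining chelated phenol under more forcing conditions; the benzyl group is removed in the final hydrogenolysis.

Step 13
Reactants: 21 methyl 2-(benzyloxy)-4-methoxy-6-methylbenzoate; 22 N-methoxy-N-methylhexanamide
Product: 23 methyl 2-(benzyloxy)-4-methoxy-6-(2-oxoheptyl)benzoate
Conditions: LiN(i-Pr)2 (2.2 equiv), THF, −78 °C; then 22, −78 → −20 °C; sat. aq. NH4Cl
Reagents that add atoms: none
Why: Lateral lithiation of the ortho-toluate (the benzylic anion is an extended ester enolate) and acylation by the Weinreb amide, a standard entry to 6-(2-oxoalkyl) resorcylates. The hindered ester resists self-condensation at −78 °C.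

Step 14
Reactants: 23 methyl 2-(benzyloxy)-4-methoxy-6-(2-oxoheptyl)benzoate
Product: 24 methyl 2-(benzyloxy)-4-methoxy-6-[(2-pentyl-1,3-dioxolan-2-yl)methyl]benzoate
Conditions: (TMSOCH2)2, TMSOTf (cat.), CH2Cl2, −78 → −20 °C; pyridine quench
Reagents that add atoms: 1,2-bis(trimethylsilyloxy)ethane, C[Si](C)(C)OCCO[Si](C)(C)C
Why: Silyl-transfer ketalisation at low temperature under aprotic conditions, chosen over hot protic acid so that the ketone does not close onto the neighbouring ester to give the isocoumarin.

Step 15
Reactants: 24 methyl 2-(benzyloxy)-4-methoxy-6-[(2-pentyl-1,3-dioxolan-2-yl)methyl]benzoate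
Product: 25 2-(benzyloxy)-4-methoxy-6-[(2-pentyl-1,3-dioxolan-2-yl)methyl]benzoic acid
Conditions: KOH, DMSO/H2O, 90 °C; then 1 M HCl to pH 4, 0 °C
Reagents that add atoms: potassium hydroxide, [K+].[OH-]
Why: Saponification of a di-ortho-substituted methyl benzoate needs poorly solvated hydroxide and heat; the dioxolane and benzyl ether are stable to base, and the cold, mildly acidic work-up spares the ketal.

Step 16
Reactants: 25 2-(benzyloxy)-4-methoxy-6-[(2-pentyl-1,3-dioxolan-2-yl)methyl]benzoic acid; 18 benzyl 4-hydroxy-2-methoxy-6-(2-oxoheptyl)benzoate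
Product: 26 benzyl 4-({2-(benzyloxy)-4-methoxy-6-[(2-pentyl-1,3-dioxolan-2-yl)methyl]benzoyl}oxy)-2-methoxy-6-(2-oxoheptyl)benzoate
Conditions: EDC·HCl, DMAP, CH2Cl2, rt
Reagents that add atoms: none
Why: Steglich esterification, the usual way to make depside bonds from O-benzylated di-ortho-substituted benzoic acids; the acylpyridinium ion is captured by the acidic para-ester phenol. The conditions are neutral enough for the ketal, and the ring B ketone is not acylated.

Step 17
Reactants: 26 benzyl 4-({2-(benzyloxy)-4-methoxy-6-[(2-pentyl-1,3-dioxolan-2-yl)methyl]benzoyl}oxy)-2-methoxy-6-(2-oxoheptyl)benzoate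
Product: 27 benzyl 4-{[2-(benzyloxy)-4-methoxy-6-(2-oxoheptyl)benzoyl]oxy}-2-methoxy-6-(2-oxoheptyl)benzoate
Conditions: 1 M aq. HCl, THF, rt
Reagents that add atoms: water, O
Why: Acid hydrolysis of a dialkyl-ketone dioxolane proceeds at room temperature in dilute acid, conditions under which aryl and benzyl esters are stable.

Step 18
Reactants: 27 benzyl 4-{[2-(benzyloxy)-4-methoxy-6-(2-oxoheptyl)benzoyl]oxy}-2-methoxy-6-(2-oxoheptyl)benzoate
Product: 28 4-{[2-hydroxy-4-methoxy-6-(2-oxoheptyl)benzoyl]oxy}-2-methoxy-6-(2-oxoheptyl)benzoic acid (target)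
Conditions: H2 (1 atm), 10% Pd/C, EtOAc, rt
Reagents that add atoms: none
Why: Hydrogenolysis cleaves the benzyl ester and the aryl benzyl ether together under neutral conditions; the aliphatic ketones and the depside ester are not reduced at atmospheric pressure.

## Compound list

1 | 4-hydroxy-2-methoxybenzaldehyde | COc1cc(O)ccc1C=O | starting material
2 | 2-methoxy-4-(4-methoxybenzyloxy)benzaldehyde | COc1ccc(COc2ccc(C=O)c(OC)c2)cc1 | intermediate
3 | 2-methoxy-4-(4-methoxybenzyloxy)phenyl formate | COc1ccc(COc2ccc(OC=O)c(OC)c2)cc1 | intermediate
4 | 2-methoxy-4-(4-methoxybenzyloxy)phenol | COc1ccc(COc2ccc(O)c(OC)c2)cc1 | intermediate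
5 | 2-methoxy-4-(4-methoxybenzyloxy)phenyl N-isopropylcarbamate | COc1ccc(COc2ccc(OC(=O)NC(C)C)c(OC)c2)cc1 | intermediate
6 | 2-methoxy-4-(4-methoxybenzyloxy)phenyl N-(tert-butyldimethylsilyl)-N-isopropylcarbamate | COc1ccc(COc2ccc(OC(=O)N(C(C)C)[Si](C)(C)C(C)(C)C)c(OC)c2)cc1 | intermediate
7 | 2-methoxy-4-(4-methoxybenzyloxy)-6-(trimethylsilyl)phenyl N-(tert-butyldimethylsilyl)-N-isopropylcarbamate | COc1ccc(COc2cc(OC)c(OC(=O)N(C(C)C)[Si](C)(C)C(C)(C)C)c([Si](C)(C)C)c2)cc1 | intermediate
8 | 2-methoxy-4-(4-methoxybenzyloxy)-6-(trimethylsilyl)phenyl N-isopropylcarbamate | COc1ccc(COc2cc(OC)c(OC(=O)NC(C)C)c([Si](C)(C)C)c2)cc1 | intermediate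
9 | 2-methoxy-4-(4-methoxybenzyloxy)-6-(trimethylsilyl)phenol | COc1ccc(COc2cc(OC)c(O)c([Si](C)(C)C)c2)cc1 | intermediate
10 | 2-methoxy-4-(4-methoxybenzyloxy)-6-(trimethylsilyl)phenyl trifluoromethanesulfonate | COc1ccc(COc2cc(OC)c(OS(=O)(=O)C(F)(F)F)c([Si](C)(C)C)c2)cc1 | intermediate
11 | dibenzyl malonate | O=C(CC(=O)OCc1ccccc1)OCc1ccccc1 | starting material
12 | 3-methoxy-5-(4-methoxybenzyloxy)benzyne (1,2-didehydro-3-methoxy-5-(4-methoxybenzyloxy)benzene) | COC1=CC(OCc2ccc(OC)cc2)=CC#C1 | intermediate
13 | benzyl 2-(2-benzyloxy-2-oxoethyl)-6-methoxy-4-(4-methoxybenzyloxy)benzoate | COc1ccc(COc2cc(OC)c(C(=O)OCc3ccccc3)c(CC(=O)OCc3ccccc3)c2)cc1 | intermediate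
14 | 2-[2-(benzyloxycarbonyl)-3-methoxy-5-(4-methoxybenzyloxy)phenyl]acetic acid | COc1ccc(COc2cc(OC)c(C(=O)OCc3ccccc3)c(CC(=O)O)c2)cc1 | intermediate
15 | benzyl 2-methoxy-6-{2-[methoxy(methyl)amino]-2-oxoethyl}-4-(4-methoxybenzyloxy)benzoate | COc1ccc(COc2cc(OC)c(C(=O)OCc3ccccc3)c(CC(=O)N(C)OC)c2)cc1 | intermediate
16 | pentylmagnesium bromide | CCCCC[Mg]Br | starting material
17 | benzyl 2-methoxy-4-(4-methoxybenzyloxy)-6-(2-oxoheptyl)benzoate | CCCCCC(=O)Cc1cc(OCc2ccc(OC)cc2)cc(OC)c1C(=O)OCc1ccccc1 | intermediate
18 | benzyl 4-hydroxy-2-methoxy-6-(2-oxoheptyl)benzoate | CCCCCC(=O)Cc1cc(O)cc(OC)c1C(=O)OCc1ccccc1 | intermediate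
19 | methyl 2,4-dihydroxy-6-methylbenzoate | COC(=O)c1c(C)cc(O)cc1O | starting material
20 | methyl 2-hydroxy-4-methoxy-6-methylbenzoate | COC(=O)c1c(C)cc(OC)cc1O | intermediate
21 | methyl 2-(benzyloxy)-4-methoxy-6-methylbenzoate | COC(=O)c1c(C)cc(OC)cc1OCc1ccccc1 | intermediate
22 | N-methoxy-N-methylhexanamide | CCCCCC(=O)N(C)OC | starting material
23 | methyl 2-(benzyloxy)-4-methoxy-6-(2-oxoheptyl)benzoate | CCCCCC(=O)Cc1cc(OC)cc(OCc2ccccc2)c1C(=O)OC | intermediate
24 | methyl 2-(benzyloxy)-4-methoxy-6-[(2-pentyl-1,3-dioxolan-2-yl)methyl]benzoate | CCCCCC1(Cc2cc(OC)cc(OCc3ccccc3)c2C(=O)OC)OCCO1 | intermediate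
25 | 2-(benzyloxy)-4-methoxy-6-[(2-pentyl-1,3-dioxolan-2-yl)methyl]benzoic acid | CCCCCC1(Cc2cc(OC)cc(OCc3ccccc3)c2C(=O)O)OCCO1 | intermediate
26 | benzyl 4-({2-(benzyloxy)-4-methoxy-6-[(2-pentyl-1,3-dioxolan-2-yl)methyl]benzoyl}oxy)-2-methoxy-6-(2-oxoheptyl)benzoate | CCCCCC1(Cc2cc(OC)cc(OCc3ccccc3)c2C(=O)Oc2cc(CC(=O)CCCCC)c(C(=O)OCc3ccccc3)c(OC)c2)OCCO1 | intermediate
27 | benzyl 4-{[2-(benzyloxy)-4-methoxy-6-(2-oxoheptyl)benzoyl]oxy}-2-methoxy-6-(2-oxoheptyl)benzoate | CCCCCC(=O)Cc1cc(OC)cc(OCc2ccccc2)c1C(=O)Oc1cc(CC(=O)CCCCC)c(C(=O)OCc2ccccc2)c(OC)c1 | intermediate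
28 | 4-{[2-hydroxy-4-methoxy-6-(2-oxoheptyl)benzoyl]oxy}-2-methoxy-6-(2-oxoheptyl)benzoic acid | CCCCCC(=O)Cc1cc(OC)cc(O)c1C(=O)Oc1cc(CC(=O)CCCCC)c(C(=O)O)c(OC)c1 | target

## Step count and risk

Total step count: 18 (ring B branch: steps 1–10; ring A branch: steps 11–15; joint steps 16–18).
Longest linear sequence: 13 steps (steps 1–10, then 16–18).

Least certain steps:

**Step 6 (key step).** The aryl anion formed after C-arylation may take a proton from the malonate unit faster than it attacks the ester carbonyl, giving simple α-arylation. The acidic methylene of the product may add to a second aryne. The 5-alkoxy group may also erode the regiochemical bias of the methoxy group. Fallback, building the same benzylic ketone by toluate acylation in place of aryne insertion: it sets out from 19 and rejoins the route at 17.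
- 19 is alkylated at the unchelated hydroxyl (4-methoxybenzyl chloride, K2CO3, acetone) to methyl 2-hydroxy-4-(4-methoxybenzyloxy)-6-methylbenzoate F1.
- F1 is methylated (MeI, K2CO3, DMF) to methyl 2-methoxy-4-(4-methoxybenzyloxy)-6-methylbenzoate F2.
- F2 is saponified (KOH, aq. DMSO, 90 °C) to 2-methoxy-4-(4-methoxybenzyloxy)-6-methylbenzoic acid F3.
- F3 is benzylated (BnBr, K2CO3, DMF) to benzyl 2-methoxy-4-(4-methoxybenzyloxy)-6-methylbenzoate F4.
- Lateral lithiation of F4 with LiN(i-Pr)2 at −78 °C and acylation with 22 gives 17.

**Step 4.** Deprotonation may occur at the ring carbon between the two ether oxygens, or at the benzylic carbon of the 4-methoxybenzyl ether (followed by Wittig rearrangement), instead of ortho to the carbamate. Anionic ortho-Fries migration of the carbamoyl group on warming is a further loss. Fallback, placing silicon by halogen–lithium exchange instead of deprotonation: it sets out from 4 and rejoins at 10.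
- Iodination of the phenolate of 4 (I2, NaHCO3, aq. THF) ortho to the oxygen gives 2-iodo-6-methoxy-4-(4-methoxybenzyloxy)phenol F5.
- (Me3Si)2NH converts F5 into [2-iodo-6-methoxy-4-(4-methoxybenzyloxy)phenoxy]trimethylsilane F6.
- n-BuLi at −78 °C effects iodine–lithium exchange and 1,3 O→C silyl migration (retro-Brook rearrangement) to the lithium salt of 9, which is triflated in the same flask (Tf2O) to 10.

**Step 9.** The Grignard reagent may act as a base on the doubly activated benzylic methylene of 15, returning the amide on work-up, or may attack the aromatic benzyl ester on warming. Fallback, a non-basic ketone synthesis: it sets out from 14 and rejoins at 17.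
- 14 is converted (EtSH, EDC·HCl, DMAP, CH2Cl2) into benzyl 2-[2-(ethylsulfanyl)-2-oxoethyl]-6-methoxy-4-(4-methoxybenzyloxy)benzoate F7.
- Fukuyama coupling of F7 with pentylzinc bromide (from 16 and ZnBr2) under PdCl2(PPh3)2 catalysis in THF/toluene gives 17.

**Step 16.** The O-acylisourea of the di-ortho-substituted acid may rearrange to the unreactive N-acylurea faster than it is intercepted, so that the hindered carbonyl is never transferred to the phenol. Fallback, a preformed acyl chloride made under neutral conditions: it sets out from 25 and rejoins at 26.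
- 25 is treated with 1-chloro-N,N,2-trimethylprop-1-en-1-amine (CH2Cl2, 0 °C → rt) to give 2-(benzyloxy)-4-methoxy-6-[(2-pentyl-1,3-dioxolan-2-yl)methyl]benzoyl chloride F8.
- F8 is added to 18 with Et3N and DMAP in CH2Cl2 to give 26.

**Step 17.** Once the ring A ketone is free, acid may promote attack of its enol oxygen on the neighbouring aryl ester carbonyl. This expels the ring B phenol and closes a 3-pentylisocoumarin; the milder the acid, the slower the ketal hydrolysis. Fallback, a ketone mask removed without acid: it sets out from 23 and rejoins at 27.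
- 23 is converted (propane-1,3-dithiol, I2 (cat.), CH2Cl2) into methyl 2-(benzyloxy)-4-methoxy-6-[(2-pentyl-1,3-dithian-2-yl)methyl]benzoate F9.
- F9 is saponified (KOH, aq. DMSO, 90 °C) to 2-(benzyloxy)-4-methoxy-6-[(2-pentyl-1,3-dithian-2-yl)methyl]benzoic acid F10.
- F10 is coupled with 18 (EDC·HCl, DMAP, CH2Cl2) to benzyl 4-({2-(benzyloxy)-4-methoxy-6-[(2-pentyl-1,3-dithian-2-yl)methyl]benzoyl}oxy)-2-methoxy-6-(2-oxoheptyl)benzoate F11.
- Alkylative hydrolysis of F11 (MeI, CaCO3, aq. MeCN, 40 °C) gives 27.

## Further compounds

F1 | step 6 | methyl 2-hydroxy-4-(4-methoxybenzyloxy)-6-methylbenzoate | COC(=O)c1c(C)cc(OCc2ccc(OC)cc2)cc1O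
F2 | step 6 | methyl 2-methoxy-4-(4-methoxybenzyloxy)-6-methylbenzoate | COC(=O)c1c(C)cc(OCc2ccc(OC)cc2)cc1OC
F3 | step 6 | 2-methoxy-4-(4-methoxybenzyloxy)-6-methylbenzoic acid | Cc1cc(OCc2ccc(OC)cc2)cc(OC)c1C(=O)O
F4 | step 6 | benzyl 2-methoxy-4-(4-methoxybenzyloxy)-6-methylbenzoate | Cc1cc(OCc2ccc(OC)cc2)cc(OC)c1C(=O)OCc1ccccc1
F5 | step 4 | 2-iodo-6-methoxy-4-(4-methoxybenzyloxy)phenol | COc1ccc(COc2cc(I)c(O)c(OC)c2)cc1
F6 | step 4 | [2-iodo-6-methoxy-4-(4-methoxybenzyloxy)phenoxy]trimethylsilane | COc1ccc(COc2cc(I)c(O[Si](C)(C)C)c(OC)c2)cc1
F7 | step 9 | benzyl 2-[2-(ethylsulfanyl)-2-oxoethyl]-6-methoxy-4-(4-methoxybenzyloxy)benzoate | CCSC(=O)Cc1cc(OCc2ccc(OC)cc2)cc(OC)c1C(=O)OCc1ccccc1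
F8 | step 16 | 2-(benzyloxy)-4-methoxy-6-[(2-pentyl-1,3-dioxolan-2-yl)methyl]benzoyl chloride | CCCCCC1(Cc2cc(OC)cc(OCc3ccccc3)c2C(=O)Cl)OCCO1
F9 | step 17 | methyl 2-(benzyloxy)-4-methoxy-6-[(2-pentyl-1,3-dithian-2-yl)methyl]benzoate | CCCCCC1(Cc2cc(OC)cc(OCc3ccccc3)c2C(=O)OC)SCCCS1
F10 | step 17 | 2-(benzyloxy)-4-methoxy-6-[(2-pentyl-1,3-dithian-2-yl)methyl]benzoic acid | CCCCCC1(Cc2cc(OC)cc(OCc3ccccc3)c2C(=O)O)SCCCS1
F11 | step 17 | benzyl 4-({2-(benzyloxy)-4-methoxy-6-[(2-pentyl-1,3-dithian-2-yl)methyl]benzoyl}oxy)-2-methoxy-6-(2-oxoheptyl)benzoate | CCCCCC1(Cc2cc(OC)cc(OCc3ccccc3)c2C(=O)Oc2cc(CC(=O)CCCCC)c(C(=O)OCc3ccccc3)c(OC)c2)SCCCS1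
A1 | alternative 1 | 2,4-dimethoxybenzoic acid | COc1ccc(C(=O)O)c(OC)c1
A2 | alternative 1 | dimethylsulfoxonium 2-oxoheptylide | CCCCCC(=O)C=S(C)(C)=O
A3 | alternative 1 | 6,8-dimethoxy-3-pentyl-1H-isochromen-1-one | CCCCCC1=Cc2cc(OC)cc(OC)c2C(=O)O1
A4 | alternative 2 | 1,1-dimethoxy-3-(trimethylsilyloxy)buta-1,3-diene | COC(OC)=CC(=C)O[Si](C)(C)C
A5 | alternative 2 | benzyl 5-(tert-butyldimethylsilyloxy)dec-2-ynoate (racemic) | CCCCCC(CC#CC(=O)OCc1ccccc1)O[Si](C)(C)C(C)(C)C
A6 | alternative 2 | benzyl 2-[2-(tert-butyldimethylsilyloxy)heptyl]-4-hydroxy-6-methoxybenzoate (racemic) | CCCCCC(Cc1cc(O)cc(OC)c1C(=O)OCc1ccccc1)O[Si](C)(C)C(C)(C)C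
A7 | alternative 3 | 2,2-dimethyl-6-[2,4-dioxo-5-(2-pentyl-1,3-dioxolan-2-yl)pentyl]-4H-1,3-dioxin-4-one | CCCCCC1(CC(=O)CC(=O)CC2=CC(=O)OC(C)(C)O2)OCCO1
A8 | alternative 3 | benzyl 4-hydroxy-2-methoxy-6-[(2-pentyl-1,3-dioxolan-2-yl)methyl]benzoate | CCCCCC1(Cc2cc(O)cc(OC)c2C(=O)OCc2ccccc2)OCCO1
A9 | alternative 3 | benzyl 4-({2,4-dihydroxy-6-[(2-pentyl-1,3-dioxolan-2-yl)methyl]benzoyl}oxy)-2-methoxy-6-[(2-pentyl-1,3-dioxolan-2-yl)methyl]benzoate | CCCCCC1(Cc2cc(O)cc(O)c2C(=O)Oc2cc(CC3(CCCCC)OCCO3)c(C(=O)OCc3ccccc3)c(OC)c2)OCCO1
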